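**Retrosynthetic overview** (fatty-acid numbering, C1 = CO2H … C26 = CH3)
1. Target ⇐ methyl ester 21 ⇐ hydroxy enoate 18: the 1,2-dioxane is the last ring, closed by SN2 of a C6 triflate with HOO⁻ (inversion) and 6-exo peroxy-Michael addition onto the enoate.
2. 18 ⇐ oxolanyl γ-lactone 15/14 (half-reduction/Wittig); the oxolane, first ring of the target, ⇐ Z-hydroxyalkene 12 by Re2O7 syn-oxidative cyclisation (trans ring, erythro C6–O).
3. 12 ⇐ lactol 9 + four-carbon ester ylide (Z-Wittig); 9 ⇐ (R)-γ-lactone 8.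
4. Key bond C9–C10: 8 ⇐ diynal 4 + zinc ester homoenolate under a chiral titanium catalyst; this step sets C10, and C7, C6 and C3 are relayed from it.
5. 4 ⇐ undec-10-yn-1-ol + hex-1-yne (oxidative cross-coupling, oxidation); the 1,3-diyne is a masked Z,Z-diene, unmasked with zinc after the oxidative cyclisation.

Assumption: the SMILES is read as (3S,6S)-trans-1,2-dioxane, (2S,5R)-trans-oxolane, threo at C6/C7 and 9Z,11Z in the side chain.

**Step 1**
Reactants: 1 undec-10-yn-1-ol; 2 hex-1-yne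
Product: 3 heptadeca-10,12-diyn-1-ol
Conditions: 2 (5 equiv), NiCl2·6H2O (5 mol%), CuI (5 mol%), TMEDA (20 mol%), air, THF, rt
Reagents that add atoms: none
Why: Glaser–Hay-type aerobic oxidative cross-coupling of two terminal alkynes; the fivefold excess of cheap hexyne drives 1 to the unsymmetrical diyne, and the non-polar hexyne dimer is removed by chromatography.

**Step 2**
Reactants: 3 heptadeca-10,12-diyn-1-ol
Product: 4 heptadeca-10,12-diynal
Conditions: 2,2,6,6-tetramethylpiperidin-1-oxyl (10 mol%), PhI(OAc)2 (1.1 equiv), CH2Cl2, rt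
Reagents that add atoms: none
Why: Nitroxyl-catalysed oxidation of a primary alcohol stops at the aldehyde and leaves the diyne untouched.

**Step 3 (key step)**
Reactants: 4 heptadeca-10,12-diynal; 5 ethyl 3-iodopropanoate
Product: 8 (5R)-5-(hexadeca-9,11-diyn-1-yl)oxolan-2-one, via zinc homoenolate 6 (not isolated), via open-chain hydroxy ester 7 (not isolated)
Conditions: 5 (5 equiv), Et2Zn (neat, 7 equiv), CuI (0.3 mol%), 50 °C, then 0.1 mmHg; then Ti(OiPr)4 (2 equiv), (1R,2R)-N,N'-bis(trifluoromethylsulfonyl)cyclohexane-1,2-diamine (8 mol%), 4, toluene, −20 °C; 1 M HCl; pTsOH·H2O (5 mol%), toluene, rt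
Reagents that add atoms: none
Why: Proposed new method: iodine–zinc exchange gives the zinc ester homoenolate, whose alkyl group is passed to the chiral titanium bis(sulfonamide) complex and delivered to the Si face of the aldehyde, joining C9 (the β-carbon of a propanoate) to C10 (an aldehyde carbon), both natively electrophilic, and fixing C10 as R before acid lactonisation; the closest known reaction type is the titanium/bis(sulfonamide)-catalysed enantioselective addition of functionalised dialkylzincs to aliphatic aldehydes, together with the known zinc-to-titanium transmetalation of ester homoenolates.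

**Step 4**
Reactants: 8 (5R)-5-(hexadeca-9,11-diyn-1-yl)oxolan-2-one
Product: 9 (5R)-5-(hexadeca-9,11-diyn-1-yl)oxolan-2-ol (anomer mixture)
Conditions: iBu2AlH (1.1 equiv), CH2Cl2, −78 °C; aq. potassium sodium tartrate
Reagents that add atoms: none
Why: Half-reduction of a γ-lactone with iBu2AlH at −78 °C stops at the lactol (stable aluminium hemiacetal); C10 is untouched.

**Step 5**
Reactants: 9 (5R)-5-(hexadeca-9,11-diyn-1-yl)oxolan-2-ol; 10 (4-ethoxy-4-oxobutyl)triphenylphosphonium bromide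
Product: 12 ethyl (4Z,8R)-8-hydroxytetracos-4-ene-17,19-diynoate, via phosphonium ylide 11 (not isolated)
Conditions: 10 (2.6 equiv), KN(SiMe3)2 (2.5 equiv), THF, −78 → 0 °C; then 9, −78 °C → rt
Reagents that add atoms: none
Why: Wittig olefination of the open hydroxy-aldehyde form of the lactol with a non-stabilised ylide under lithium-free conditions gives the Z-alkene (expected ≥95:5), the geometry that later encodes the C6 configuration.

**Step 6**
Reactants: 12 ethyl (4Z,8R)-8-hydroxytetracos-4-ene-17,19-diynoate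
Product: 14 (5R)-5-[(2S,5R)-5-(hexadeca-9,11-diyn-1-yl)oxolan-2-yl]oxolan-2-one, via oxolanyl hydroxy ester 13 (not isolated)
Conditions: Re2O7 (2.5 equiv), (CF3CO)2O (3 equiv), THF, rt, then evaporate; 12, CH2Cl2, 0 °C → rt; aq. NaHCO3; pTsOH·H2O (5 mol%), CH2Cl2, rt
Reagents that add atoms: Re2O7, O=[Re](=O)(=O)O[Re](=O)(=O)=O (one oxo oxygen becomes the C6 oxygen)
Why: Kennedy-type syn-oxidative cyclisation: the C10 alkoxy perrhenate adds its alkoxide oxygen and one oxo oxygen to the same face of the Z-alkene, giving the 2,5-trans oxolane (C7 S, relayed from C10) and, because the addition is syn, the erythro C6 carbinol (R), which then lactonises onto the ester.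

**Step 7**
Reactants: 14 (5R)-5-[(2S,5R)-5-(hexadeca-9,11-diyn-1-yl)oxolan-2-yl]oxolan-2-one
Product: 15 (5R)-5-[(2S,5R)-5-[(9Z,11Z)-hexadeca-9,11-dien-1-yl]oxolan-2-yl]oxolan-2-one
Conditions: Zn dust (activated with Cu(OAc)2·H2O, then AgNO3), MeOH/H2O/THF (2:1:1), 40 °C
Reagents that add atoms: none
Why: Boland reduction: activated zinc reduces only conjugated triple bonds, by cis delivery of hydrogen, giving the Z,Z-diene while lactone and oxolane are inert.

**Step 8**
Reactants: 15 (5R)-5-[(2S,5R)-5-[(9Z,11Z)-hexadeca-9,11-dien-1-yl]oxolan-2-yl]oxolan-2-one; 16 methyl (triphenyl-λ5-phosphanylidene)acetate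
Product: 18 methyl (2E,6R)-6-hydroxy-6-[(2S,5R)-5-[(9Z,11Z)-hexadeca-9,11-dien-1-yl]oxolan-2-yl]hex-2-enoate, via lactol 17 (not isolated)
Conditions: iBu2AlH (1.1 equiv), CH2Cl2, −78 °C; then 16 (2.5 equiv), −78 °C → rt; aq. potassium sodium tartrate
Reagents that add atoms: none
Why: One-pot lactone half-reduction and Wittig olefination with a stabilised ylide gives the E-enoate and frees the C6 hydroxyl without touching any stereocentre.

**Step 9**
Reactants: 18 methyl (2E,6R)-6-hydroxy-6-[(2S,5R)-5-[(9Z,11Z)-hexadeca-9,11-dien-1-yl]oxolan-2-yl]hex-2-enoate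
Product: 21 methyl 2-[(3S,6S)-6-[(2S,5R)-5-[(9Z,11Z)-hexadeca-9,11-dien-1-yl]oxolan-2-yl]-1,2-dioxan-3-yl]acetate, via triflate 19 (not isolated), via hydroperoxide 20 (not isolated)
Conditions: (CF3SO2)2O (1.2 equiv), 2,6-lutidine (2 equiv), CH2Cl2, −78 °C; cannulated into 50% aq. H2O2 (30 equiv), KOH (2.2 equiv), THF, 0 °C → rt
Reagents that add atoms: hydrogen peroxide, OO
Why: SN2 displacement of the secondary triflate by hydroperoxide anion inverts C6 (R to S, erythro to threo), and the peroxide anion then closes the ring by 6-exo peroxy-Michael addition through a chair with both substituents equatorial, giving the 3,6-trans (3S) dioxane, which is also the thermodynamic isomer under the reversible basic conditions.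

**Step 10**
Reactants: 21 methyl 2-[(3S,6S)-6-[(2S,5R)-5-[(9Z,11Z)-hexadeca-9,11-dien-1-yl]oxolan-2-yl]-1,2-dioxan-3-yl]acetate
Product: 22 stolonic acid B, 2-[(3S,6S)-6-[(2S,5R)-5-[(9Z,11Z)-hexadeca-9,11-dien-1-yl]oxolan-2-yl]-1,2-dioxan-3-yl]acetic acid
Conditions: LiOH·H2O (3 equiv), THF/H2O (3:1), 0 °C → rt; then 1 M HCl to pH 3–4, 0 °C
Reagents that add atoms: lithium hydroxide, [Li+].[OH-]
Why: Mild saponification of the methyl ester; the dialkyl peroxide, the Z,Z-diene and all four stereocentres tolerate LiOH at or below room temperature.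

**Compound list**
1 | undec-10-yn-1-ol | C#CCCCCCCCCCO | starting material
2 | hex-1-yne | CCCCC#C | starting material
3 | heptadeca-10,12-diyn-1-ol | CCCCC#CC#CCCCCCCCCCO | intermediate
4 | heptadeca-10,12-diynal | CCCCC#CC#CCCCCCCCCC=O | intermediate
5 | ethyl 3-iodopropanoate | CCOC(=O)CCI | starting material
6 | bis(3-ethoxy-3-oxopropyl)zinc | CCOC(=O)CC[Zn]CCC(=O)OCC | intermediate (not isolated)
7 | ethyl (4R)-4-hydroxyicosa-13,15-diynoate | CCCCC#CC#CCCCCCCCC[C@@H](O)CCC(=O)OCC | intermediate (not isolated)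
8 | (5R)-5-(hexadeca-9,11-diyn-1-yl)oxolan-2-one | CCCCC#CC#CCCCCCCCC[C@@H]1CCC(=O)O1 | intermediate
9 | (5R)-5-(hexadeca-9,11-diyn-1-yl)oxolan-2-ol (anomer mixture) | CCCCC#CC#CCCCCCCCC[C@@H]1CCC(O)O1 | intermediate
10 | (4-ethoxy-4-oxobutyl)triphenylphosphonium bromide | CCOC(=O)CCC[P+](c1ccccc1)(c1ccccc1)c1ccccc1.[Br-] | starting material
11 | ethyl 4-(triphenyl-λ5-phosphanylidene)butanoate | CCOC(=O)CCC=P(c1ccccc1)(c1ccccc1)c1ccccc1 | intermediate (not isolated)
12 | ethyl (4Z,8R)-8-hydroxytetracos-4-ene-17,19-diynoate | CCCCC#CC#CCCCCCCCC[C@@H](O)CC/C=C\CCC(=O)OCC | intermediate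
13 | ethyl (4R)-4-hydroxy-4-[(2S,5R)-5-(hexadeca-9,11-diyn-1-yl)oxolan-2-yl]butanoate | CCCCC#CC#CCCCCCCCC[C@@H]1CC[C@@H]([C@H](O)CCC(=O)OCC)O1 | intermediate (not isolated)
14 | (5R)-5-[(2S,5R)-5-(hexadeca-9,11-diyn-1-yl)oxolan-2-yl]oxolan-2-one | CCCCC#CC#CCCCCCCCC[C@@H]1CC[C@@H]([C@H]2CCC(=O)O2)O1 | intermediate
15 | (5R)-5-[(2S,5R)-5-[(9Z,11Z)-hexadeca-9,11-dien-1-yl]oxolan-2-yl]oxolan-2-one | CCCC/C=C\C=C/CCCCCCCC[C@@H]1CC[C@@H]([C@H]2CCC(=O)O2)O1 | intermediate
16 | methyl (triphenyl-λ5-phosphanylidene)acetate | COC(=O)C=P(c1ccccc1)(c1ccccc1)c1ccccc1 | starting material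
17 | (5R)-5-[(2S,5R)-5-[(9Z,11Z)-hexadeca-9,11-dien-1-yl]oxolan-2-yl]oxolan-2-ol (anomer mixture) | CCCC/C=C\C=C/CCCCCCCC[C@@H]1CC[C@@H]([C@H]2CCC(O)O2)O1 | intermediate (not isolated)
18 | methyl (2E,6R)-6-hydroxy-6-[(2S,5R)-5-[(9Z,11Z)-hexadeca-9,11-dien-1-yl]oxolan-2-yl]hex-2-enoate | CCCC/C=C\C=C/CCCCCCCC[C@@H]1CC[C@@H]([C@H](O)CC/C=C/C(=O)OC)O1 | intermediate
19 | methyl (2E,6R)-6-[(2S,5R)-5-[(9Z,11Z)-hexadeca-9,11-dien-1-yl]oxolan-2-yl]-6-{[(trifluoromethyl)sulfonyl]oxy}hex-2-enoate | CCCC/C=C\C=C/CCCCCCCC[C@@H]1CC[C@@H]([C@H](OS(=O)(=O)C(F)(F)F)CC/C=C/C(=O)OC)O1 | intermediate (not isolated)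
20 | methyl (2E,6S)-6-hydroperoxy-6-[(2S,5R)-5-[(9Z,11Z)-hexadeca-9,11-dien-1-yl]oxolan-2-yl]hex-2-enoate | CCCC/C=C\C=C/CCCCCCCC[C@@H]1CC[C@@H]([C@@H](OO)CC/C=C/C(=O)OC)O1 | intermediate (not isolated)
21 | methyl 2-[(3S,6S)-6-[(2S,5R)-5-[(9Z,11Z)-hexadeca-9,11-dien-1-yl]oxolan-2-yl]-1,2-dioxan-3-yl]acetate | CCCC/C=C\C=C/CCCCCCCC[C@@H]1CC[C@@H]([C@@H]2CC[C@@H](CC(=O)OC)OO2)O1 | intermediate
22 | stolonic acid B | CCCC/C=C\C=C/CCCCCCCC[C@@H]1CC[C@@H]([C@@H]2CC[C@@H](CC(=O)O)OO2)O1 | target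

**Step count:** 10 steps in total. **Longest linear sequence:** 10 steps (1 → 3 → 4 → 8 → 9 → 12 → 14 → 15 → 18 → 21 → 22).

**Three steps most likely to fail**

Step 3. The internally chelated zinc ester homoenolate may transfer to titanium too slowly at −20 °C, giving low conversion or eroded enantioselectivity. The fallback sets out from 4 and comes back at 8. A thiazolium-carbene Stetter addition (3-benzyl-5-(2-hydroxyethyl)-4-methylthiazolium chloride, Et3N) of the acyl anion equivalent of 4 to ethyl acrylate gives ethyl 4-oxoicosa-13,15-diynoate F1. Saponification gives 4-oxoicosa-13,15-diynoic acid F2. Biocatalytic reduction of the 4-oxo acid (baker's yeast or an isolated R-selective ketoreductase, the known route from 4-oxoalkanoic acids to (R)-γ-lactones) and acidification then give lactone 8.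

Step 6. The perrhenate cyclisation of a 1,2-disubstituted Z-alkene may be low-yielding, or trifluoroacetylation of the C10 hydroxyl may compete. The fallback sets out from 9 and comes back at 14, replacing syn addition to a Z-alkene by anti addition to an E-alkene.
- Ethyl 4-bromobutanoate and 1-phenyl-1H-tetrazole-5-thiol (K2CO3) give ethyl 4-[(1-phenyl-1H-tetrazol-5-yl)sulfanyl]butanoate F3, which mCPBA oxidises to ethyl 4-[(1-phenyl-1H-tetrazol-5-yl)sulfonyl]butanoate F4.
- Julia–Kocienski olefination of lactol 9 with F4 (KN(SiMe3)2, DME, −60 °C) gives ethyl (4E,8R)-8-hydroxytetracos-4-ene-17,19-diynoate F5.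
- Shi epoxidation with the D-fructose-derived ketone 1,2:4,5-di-O-isopropylidene-β-D-erythro-2,3-hexodiulo-2,6-pyranose and KHSO5 (as 2KHSO5·KHSO4·K2SO4, buffered with K2CO3) gives ethyl 3-[(2R,3R)-3-[(3R)-3-hydroxynonadeca-12,14-diyn-1-yl]oxiran-2-yl]propanoate F6.
- Camphorsulfonic acid then triggers 5-exo opening at C7 with inversion, leading through 13 to lactone 14 with the same 2,5-trans, erythro arrangement.

Step 9. The triflate next to the oxolane oxygen can eliminate, ring-expand to an oxane through oxygen participation, or be alkylated twice, and the methyl ester can be attacked by HOO⁻; the 3,6-cis dioxane may also form. The fallback sets out from 18 and comes back at 21, using a protected hydroperoxide nucleophile under non-hydrolytic conditions.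
- MsCl/Et3N gives methyl (2E,6R)-6-[(2S,5R)-5-[(9Z,11Z)-hexadeca-9,11-dien-1-yl]oxolan-2-yl]-6-[(methylsulfonyl)oxy]hex-2-enoate F7.
- Its displacement (CsOH, DMF) by 2-methoxypropan-2-yl hydroperoxide F8, made from 2-methoxypropene and ethereal H2O2, gives with inversion methyl (2E,6S)-6-[(2S,5R)-5-[(9Z,11Z)-hexadeca-9,11-dien-1-yl]oxolan-2-yl]-6-[(2-methoxypropan-2-yl)peroxy]hex-2-enoate F9.
- Aqueous acetic acid unmasks hydroperoxide 20, and Et2NH in CF3CH2OH closes it to 21, equilibrating towards the trans-diequatorial ring.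

**Further compounds**
F1 | step 3 | ethyl 4-oxoicosa-13,15-diynoate | CCCCC#CC#CCCCCCCCCC(=O)CCC(=O)OCC
F2 | step 3 | 4-oxoicosa-13,15-diynoic acid | CCCCC#CC#CCCCCCCCCC(=O)CCC(=O)O
F3 | step 6 | ethyl 4-[(1-phenyl-1H-tetrazol-5-yl)sulfanyl]butanoate | CCOC(=O)CCCSc1nnnn1-c1ccccc1
F4 | step 6 | ethyl 4-[(1-phenyl-1H-tetrazol-5-yl)sulfonyl]butanoate | CCOC(=O)CCCS(=O)(=O)c1nnnn1-c1ccccc1
F5 | step 6 | ethyl (4E,8R)-8-hydroxytetracos-4-ene-17,19-diynoate | CCCCC#CC#CCCCCCCCC[C@@H](O)CC/C=C/CCC(=O)OCC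
F6 | step 6 | ethyl 3-[(2R,3R)-3-[(3R)-3-hydroxynonadeca-12,14-diyn-1-yl]oxiran-2-yl]propanoate | CCCCC#CC#CCCCCCCCC[C@@H](O)CC[C@H]1O[C@@H]1CCC(=O)OCC
F7 | step 9 | methyl (2E,6R)-6-[(2S,5R)-5-[(9Z,11Z)-hexadeca-9,11-dien-1-yl]oxolan-2-yl]-6-[(methylsulfonyl)oxy]hex-2-enoate | CCCC/C=C\C=C/CCCCCCCC[C@@H]1CC[C@@H]([C@H](OS(C)(=O)=O)CC/C=C/C(=O)OC)O1
F8 | step 9 | 2-methoxypropan-2-yl hydroperoxide | COC(C)(C)OO
F9 | step 9 | methyl (2E,6S)-6-[(2S,5R)-5-[(9Z,11Z)-hexadeca-9,11-dien-1-yl]oxolan-2-yl]-6-[(2-methoxypropan-2-yl)peroxy]hex-2-enoate | CCCC/C=C\C=C/CCCCCCCC[C@@H]1CC[C@@H]([C@@H](OOC(C)(C)OC)CC/C=C/C(=O)OC)O1
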